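An exchange between left-handed substrate and right-handed substrate too slow to be seen is what the amber run reads like: its product excess falls from 47.6 % at 10.0 s to 29.7 % at 80.0 s, as it does with no exchange, whereas instant exchange holds an excess level.

in all of them: gas 160 mM (held); free catalyst 2.5 mol%; racemization catalyst 5 mol%; impurity 60 mM

| run | left-handed substrate | right-handed substrate | remark | time |
|---|---|---|---|---|
| amber | 1 M | 1 M | run made earlier |  |
| flask | 2.0 M | 2.0 M |  | 4.0 min |

- amber (time / s: left-handed product / %, right-handed product / %): 10.0: 6.2, 2.2; 15.0: 7.1, 2.0; 25.0: 13.2, 5.4; 40.0: 17.9, 8.7; 80.0: 34.5, 18.7

(readings scatter by 1 percentage point)

- free catalyst is single-handed; left-handed substrate and right-handed substrate are mirror images of each other, charged as a racemate, each of them at the stated concentration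
- the analysis behind the earlier runs scatters by 1 percentage point, standard deviation
- at the start none of the gas is in solution
- an excess is the difference of the two amounts in percent of their sum
- an excess is below zero if the other one leads
- no earlier run changes the charge of racemization catalyst; that part of a forecast is a guess
- no earlier run changes the charge of free catalyst; that part of a forecast is a guess

1. left-handed product and right-handed product together, in percent of the left-handed substrate and right-handed substrate charged together, at 4.0 min
2. excess of left-handed product over right-handed product in the product at 4.0 min
3. whether the exchange between left-handed substrate and right-handed substrate keeps pace with the reaction: how far the product's excess at 4.0 min gets from its value without exchange to its value with instant exchange (above 80 % keeps pace, below 20 % hardly takes part, else lags behind)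

Two amounts stand behind that reading: the racemization catalyst charged and the impurity charged. Suppose the two consume each other one for one. The amber run then sets 50.0 mM of racemization catalyst against 60 mM of impurity, so on this count the catalyst goes first, with 10.0 mM of impurity to spare. The new flask charges the same mol% on a doubled substrate, which makes 100 mM of racemization catalyst against the same 60 mM of impurity, so there the impurity is the limiting reagent. This flask keeps 40.0 mM: that is the live catalyst L, racemization catalyst charged minus impurity charged, a share of 40.0 % of the charge. No earlier run shows how fast L exchanges the substrates, so this reckoning expects exchange in the flask and gives it no speed.

The forecast gives 93 %, 14 % and "lags behind", on the ground that “some racemization catalyst survives”.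

The flask gives 91.1 % and 12.9 % at 4.0 min, and the exchange hardly takes part, at 11 % of the way. Racemization catalyst stands at 40.0 % of its charge at 2.00 min.

    racemization catalyst + impurity → spent catalyst (k = 19.0 /M/s)
    gas ⇌ partner, rate k2*(csat - [partner]) (kL = 0.120 /s)
    left-handed substrate + racemization catalyst ⇌ right-handed substrate + racemization catalyst, rate k3*[racemization catalyst]*[left-handed substrate] forward; the back reaction follows from the equilibrium constant (k = 0.0220 /M/s)
    partner + free catalyst + left-handed substrate → free catalyst + left-handed product (k = 12.0 /M²/s)
    partner + free catalyst + right-handed substrate → free catalyst + right-handed product (k = 4.70 /M²/s)

With 0.022 /M/s, L gives the difference between the two substrates a half-life of 6.56 min under exchange alone, longer than the 4.0 min of the flask. The neighbour flask charged with 12 mol% of racemization catalyst has L = 180 mM, which is 75.0 % of its charge; it holds 75.0 % and reaches a product excess of 22.3 %.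

(The data are calculated with constants of no real substance; scatter was added.)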